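Ring A (the cyclohex-2-ene-1,4-dione) is disconnected last at its isolated cis-CH=CH unit, the two CH carbons between the ring A carbonyls; these carbonyl carbons sit on adjacent ring B atoms, the O-bearing quaternary carbon common to rings A, B and D and the sp2 carbon common to A and B. Ring-closing metathesis therefore closes ring A and installs its enone alkene in one operation from a BCD tricycle carrying a vinyl carbinol and a vinyl ketone on these two atoms. The tricycle comes from (S)-linalool and an iodo-dioxinone by Heck coupling, an intramolecular Diels–Alder reaction (rings B and C) and a palladium-catalysed vinyl epoxide cyclisation (ring D); a final oxidation gives the target.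

Key step: step 12

Remark: (S)-(+)-linalool of high enantiomeric purity is assumed to be purchasable; the epoxide carbons of 10 and 11, the ring D carbinol of 12–15 and the ring A carbinol of 14 and 15 are written without configuration because these centres converge or are erased later.

Ring letters: A = cyclohexenedione, B = central cyclohexene, C = cyclopentane, D = furanone.

Step 1
Reactants: 1 2,2,6-trimethyl-4H-1,3-dioxin-4-one
Product: 2 2,2-dimethyl-4-oxo-4H-1,3-dioxine-6-carbaldehyde
Conditions: SeO2, 1,4-dioxane, 90 °C
Reagents that add atoms: selenium dioxide O=[Se]=O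
Why: Riley oxidation of the vinylogous methyl group (ene reaction, then [2,3]-shift) should stop at the conjugated, non-enolisable aldehyde; no stereocentre is formed.

Step 2
Reactants: 2 2,2-dimethyl-4-oxo-4H-1,3-dioxine-6-carbaldehyde
Product: 3 6-(dimethoxymethyl)-2,2-dimethyl-4H-1,3-dioxin-4-one
Conditions: HC(OMe)3, p-TsOH (cat.), CH2Cl2, rt
Reagents that add atoms: trimethyl orthoformate COC(OC)OC
Why: Acid-catalysed acetalisation, with the orthoformate as methanol source and water scavenger, masks this formyl group so that only one free aldehyde is present later; no stereocentre is formed.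

Step 3
Reactants: 3 6-(dimethoxymethyl)-2,2-dimethyl-4H-1,3-dioxin-4-one
Product: 4 6-(dimethoxymethyl)-5-iodo-2,2-dimethyl-4H-1,3-dioxin-4-one
Conditions: NIS, AcOH (cat.), CH2Cl2, rt, dark
Reagents that add atoms: N-iodosuccinimide O=C1CCC(=O)N1I
Why: Electrophilic iodination at C-5, the nucleophilic enol-ether β-carbon of the vinylogous carbonate, gives the vinyl iodide for the coupling; no stereocentre is formed.

Step 4
Reactants: 5 (S)-(+)-linalool, (3S)-3,7-dimethylocta-1,6-dien-3-ol
Product: 6 (2E,6S)-6-hydroxy-2,6-dimethylocta-2,7-dienal
Conditions: SeO2, 1,4-dioxane, 80 °C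
Reagents that add atoms: selenium dioxide O=[Se]=O
Why: Riley allylic oxidation selects the E-methyl group of the trisubstituted alkene and should carry it to the E-enal, leaving the vinyl group and the tertiary carbinol stereocentre of the starting material untouched.

Step 5
Reactants: 4 6-(dimethoxymethyl)-5-iodo-2,2-dimethyl-4H-1,3-dioxin-4-one; 6 (2E,6S)-6-hydroxy-2,6-dimethylocta-2,7-dienal
Product: 7 (2E,6S,7E)-8-[6-(dimethoxymethyl)-2,2-dimethyl-4-oxo-4H-1,3-dioxin-5-yl]-6-hydroxy-2,6-dimethylocta-2,7-dienal
Conditions: Pd(OAc)2 (5 mol %), n-Bu4NCl, NaHCO3, DMF, 50 °C
Reagents that add atoms: none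
Why: Mizoroki–Heck vinylation of the terminal alkene places the dioxinonyl group on the CH2 terminus, and syn β-hydride elimination can only use the hydrogen of the internal carbon because the next carbon is quaternary, so the E-diene should form without isomerisation and with the carbinol centre untouched.

Step 6
Reactants: 7 (2E,6S,7E)-8-[6-(dimethoxymethyl)-2,2-dimethyl-4-oxo-4H-1,3-dioxin-5-yl]-6-hydroxy-2,6-dimethylocta-2,7-dienal
Product: 8 Diels–Alder adduct: trans-fused rings B and C with a 2,2-dimethyl-1,3-dioxan-4-one fused across the O-bearing quaternary carbon and the alkene carbon of ring B; dimethoxymethyl on that quaternary carbon; methyl and formyl on the neighbouring quaternary carbon (formyl cis to the dioxanone oxygen, methyl cis to the ring C methylene); tertiary OH and methyl on ring C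
Conditions: toluene (10 mM), BHT (cat.), 85 °C
Reagents that add atoms: none
Why: Intramolecular Diels–Alder reaction of the 1-alkoxy-2-acyl diene (dioxinone C-6=C-5 plus the E-vinyl group) with the tethered E-enal closes rings B and C at once below the temperature at which the dioxinone cycloreverts quickly; the dioxinone ring locks its oxygen in the outer position of the diene terminus so that it ends cis to the endo formyl group, the three-atom tether with endo formyl gives the trans B/C fusion, the E-enal geometry puts the new methyl cis to the ring C methylene, and the tertiary carbinol directs the diene face by allylic 1,3-strain (hydroxyl, the smaller group, eclipsing the diene hydrogen).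

Step 7
Reactants: 8 Diels–Alder adduct; 9 prenyl bromide (1-bromo-3-methylbut-2-ene)
Product: 10 vinyl epoxide: the formyl group of 8 converted into a 3-(2-methylprop-1-enyl)oxiran-2-yl group (mixture of epoxide diastereomers)
Conditions: tetrahydrothiophene, Cs2CO3, MeCN, rt
Reagents that add atoms: none
Why: Corey–Chaykovsky epoxidation by the allylic sulfonium ylide made in the flask adds the five-carbon unit to the non-enolisable aldehyde while the dioxanone keeps the tertiary oxygen masked against retro-aldol cleavage; the two epoxide centres form as a mixture that converges in step 9.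

Step 8
Reactants: 10 vinyl epoxide
Product: 11 ring-opened hydroxy amide: tertiary alcohol on the quaternary ring B carbon, N-methoxy-N-methyl carboxamide on the ring B alkene carbon, vinyl epoxide and acetal unchanged
Conditions: MeNH(OMe)·HCl, i-PrMgCl, THF, −20 → 0 °C
Reagents that add atoms: N,O-dimethylhydroxylamine hydrochloride CNOC.Cl
Why: Aminolysis of the acylal lactone by the chloromagnesium amide gives the N-methoxy-N-methyl amide, and the released hemiketal alkoxide loses acetone to free the tertiary hydroxyl group; no stereocentre is touched.

Step 9
Reactants: 11 ring-opened hydroxy amide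
Product: 12 BCD tricycle: ring D is a 3-hydroxy-2-(2-methylprop-1-enyl)tetrahydrofuran cis-fused to ring B, with the isobutenyl group on the ring B side of ring D; acetal and amide unchanged
Conditions: Pd(PPh3)4 (5 mol %), THF, rt
Reagents that add atoms: none
Why: Zerovalent palladium ionises the vinyl epoxide to a π-allylpalladium alkoxide (Tsuji–Trost manifold) whose faces interconvert through the η1 form at the gem-dimethyl terminus, so both epoxide diastereomers should converge; the tertiary hydroxyl then closes ring D by 5-exo attack on the proximal allyl terminus anti to palladium, with the allyl arm turned away from the dimethoxymethyl group, which should place the isobutenyl group as in the target, the cis B/D fusion being enforced by the five-membered ring.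

Step 10
Reactants: 12 BCD tricycle with acetal
Product: 13 BCD tricycle with the acetal replaced by a formyl group on the quaternary ring B carbon
Conditions: 1 M HCl, THF, rt
Reagents that add atoms: water O
Why: Acid hydrolysis of the dimethyl acetal releases the non-enolisable α-alkoxy aldehyde, while the allylic ether, the amide and the tertiary alcohol should survive dilute acid at room temperature; no stereocentre is involved.

Step 11
Reactants: 13 BCD tricycle aldehyde
Product: 14 metathesis precursor: 1-hydroxyprop-2-enyl group on the quaternary ring B carbon and acryloyl group on the adjacent ring B alkene carbon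
Conditions: CH2=CHMgBr (6 equiv), THF, −78 → 0 °C
Reagents that add atoms: vinylmagnesium bromide C=C[Mg]Br
Why: Grignard addition to the aldehyde gives the vinyl carbinol, and acyl substitution at the N-methoxy-N-methyl amide (stable magnesium chelate, no over-addition) gives the vinyl ketone after an acidic inverse quench that keeps the released amine from adding to the enone; the new carbinol centre is a mixture that step 13 erases.

Step 12
Reactants: 14 metathesis precursor
Product: 15 tetracyclic hydroxy enone: ring A closed as a 4-hydroxycyclohex-2-enone; ring D carbinol still present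
Conditions: second-generation Grubbs catalyst (5 mol %), CH2Cl2 (5 mM), 40 °C
Reagents that add atoms: none
Why: Olefin metathesis through ruthenacyclobutanes: the ruthenium alkylidene loads onto the vinyl group of the allylic alcohol, [2+2] cycloaddition to the vinyl ketone and cycloreversion expel ethylene and close ring A. The closest known reaction type is ring-closing metathesis of a 3-hydroxy-1,7-dien-6-one to a 4-hydroxycyclohex-2-enone. Ring A is closed by joining the two vinyl CH carbons into the ring cis-CH=CH (six-membered ring; the Z geometry is enforced by the ring size). No stereocentre is created: the ring A carbinol is a mixture that step 13 erases, and the six defined centres lie outside the reacting bonds. The selectivity needed is chemoselectivity among four C=C bonds, secured because only the two monosubstituted vinyl groups can enter the catalytic cycle (the trisubstituted isobutenyl alkene and the trisubstituted, conjugated ring B alkene are inert) and because both vinyl groups sit on adjacent ring B atoms, so closure at 5 mM should outrun oligomerisation.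

Step 13
Reactants: 15 tetracyclic hydroxy enone
Product: 16 target (CNP0156201.1)
Conditions: Dess–Martin periodinane (3 equiv), pyridine, CH2Cl2, 0 °C → rt
Reagents that add atoms: none
Why: Dess–Martin oxidation should convert the ring A allylic carbinol into the enedione and the ring D carbinol into the furanone in one operation while the tertiary alcohol is inert, and the buffered, non-basic conditions should keep the newly enolisable O–CH centre of ring D from epimerising or from shifting its alkene into conjugation.

Compound list
1 | 2,2,6-trimethyl-4H-1,3-dioxin-4-one | CC1=CC(=O)OC(C)(C)O1 | starting material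
2 | 2,2-dimethyl-4-oxo-4H-1,3-dioxine-6-carbaldehyde | O=CC1=CC(=O)OC(C)(C)O1 | intermediate
3 | 6-(dimethoxymethyl)-2,2-dimethyl-4H-1,3-dioxin-4-one | COC(OC)C1=CC(=O)OC(C)(C)O1 | intermediate
4 | 6-(dimethoxymethyl)-5-iodo-2,2-dimethyl-4H-1,3-dioxin-4-one | COC(OC)C1=C(I)C(=O)OC(C)(C)O1 | intermediate
5 | (S)-(+)-linalool | C=C[C@@](C)(O)CCC=C(C)C | starting material
6 | (2E,6S)-6-hydroxy-2,6-dimethylocta-2,7-dienal | C=C[C@@](C)(O)CC/C=C(\C)C=O | intermediate
7 | (2E,6S,7E)-8-[6-(dimethoxymethyl)-2,2-dimethyl-4-oxo-4H-1,3-dioxin-5-yl]-6-hydroxy-2,6-dimethylocta-2,7-dienal | COC(OC)C1=C(/C=C/[C@@](C)(O)CC/C=C(\C)C=O)C(=O)OC(C)(C)O1 | intermediate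
8 | Diels–Alder adduct (rings B and C, fused dioxanone, formyl) | COC(OC)[C@]12OC(C)(C)OC(=O)C1=C[C@@H]3[C@H](CC[C@]3(C)O)[C@@]2(C)C=O | intermediate
9 | prenyl bromide (1-bromo-3-methylbut-2-ene) | CC(C)=CCBr | starting material
10 | vinyl epoxide of 8 (epoxide diastereomers) | COC(OC)[C@]12OC(C)(C)OC(=O)C1=C[C@@H]3[C@H](CC[C@]3(C)O)[C@@]2(C)C4OC4C=C(C)C | intermediate
11 | hydroxy N-methoxy-N-methyl amide with vinyl epoxide | COC(OC)[C@]1(O)C(C(=O)N(C)OC)=C[C@@H]2[C@H](CC[C@]2(C)O)[C@@]1(C)C3OC3C=C(C)C | intermediate
12 | BCD tricycle with acetal and amide (ring D carbinol epimers) | CC(C)=C[C@H]1O[C@@]2(C(OC)OC)C(C(=O)N(C)OC)=C[C@@H]3[C@H](CC[C@]3(C)O)[C@@]2(C)C1O | intermediate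
13 | BCD tricycle with formyl and amide | CC(C)=C[C@H]1O[C@@]2(C=O)C(C(=O)N(C)OC)=C[C@@H]3[C@H](CC[C@]3(C)O)[C@@]2(C)C1O | intermediate
14 | BCD tricycle with vinyl carbinol and vinyl ketone | CC(C)=C[C@H]1O[C@@]2(C(O)C=C)C(C(=O)C=C)=C[C@@H]3[C@H](CC[C@]3(C)O)[C@@]2(C)C1O | intermediate
15 | tetracyclic hydroxy enone with ring D carbinol | CC(C)=C[C@H]1O[C@@]23C(O)C=CC(=O)C2=C[C@@H]2[C@H](CC[C@]2(C)O)[C@@]3(C)C1O | intermediate
16 | target CNP0156201.1 | CC(C)=C[C@H]1O[C@@]23C(=O)C=CC(=O)C2=C[C@@H]2[C@H](CC[C@]2(C)O)[C@@]3(C)C1=O | target

Total step count: 13 (steps 1–3 for the dioxinone fragment, step 4 for the linalool fragment, steps 5–13 after their union).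
Longest linear sequence: 12 steps (steps 1–3, then 5–13).

Steps most likely to fail

1. Step 6. Cycloreversion of the dioxinone to an acylketene (loss of acetone) may outrun a cycloaddition that has to join two fully substituted carbons, and incomplete endo or facial control would erode the relative configuration. The fallback sets out from 7 and comes back at 11. Heating 7 with N,O-dimethylhydroxylamine in toluene at 110 °C turns the cycloreversion into the productive path, the acylketene being captured as the open-chain β-keto N-methoxy-N-methyl amide F1. TMSOTf and Et3N at −78 °C silylate the chelated enol and the tertiary alcohol to give the bis-silylated dienol ether F2, whose enol oxygen is cis to the amide carbonyl and so again occupies the outer position of the diene. This more electron-rich diene cannot fragment and should undergo the same intramolecular Diels–Alder reaction at or below 40 °C to the silyl-protected bicyclic aldehyde F3. Epoxidation as in step 7 gives the silyl-protected vinyl epoxide F4, and TBAF removes both silyl groups to give 11.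

2. Step 9. The π-allyl intermediate may close in other modes (attack of the neighbouring alkoxide at the tertiary terminus to a dihydrofuran, or hydride shift to a ketone), and facial control at the new O–CH centre may be insufficient. The fallback sets out from 8 and comes back at 12. 2-Methylbut-3-yn-2-yl methyl carbonate F5 (from 2-methylbut-3-yn-2-ol and methyl chloroformate) is hydrozirconated with Cp2Zr(H)Cl, transmetalated with Me2Zn and added to 8 to give the E-allylic alcohol with a tertiary allylic carbonate F6. Aminolysis as in step 8 gives the hydroxy amide carbonate F7. Ionisation of the carbonate with Pd2(dba)3 and the DACH-phenyl bisphosphine ligand (of the sense that gives the R-configured O–CH centre) then forms the π-allyl complex without an adjacent alkoxide, and the ligand rather than the substrate directs the 5-exo etherification to 12; both enantiomers of the ligand are available.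

3. Step 5. Migratory insertion of the hindered, electron-poor vinylpalladium species into the alkene next to a quaternary carbon may be slow, so that proto-deiodination takes over. The fallback sets out from 6 and comes back at 7. Cross-metathesis of 6 with vinylboronic acid pinacol ester (second-generation Hoveyda–Grubbs catalyst, CH2Cl2, 40 °C) gives the E-alkenyl pinacol boronate F8, and Suzuki–Miyaura coupling of F8 with 4 (PdCl2(dppf), K3PO4, THF–H2O, rt) gives 7, replacing the insertion step by transmetalation.

Further compounds
F1 | step 6 | open-chain β-keto N-methoxy-N-methyl amide from 7 | COC(OC)C(=O)C(/C=C/[C@@](C)(O)CC/C=C(\C)C=O)C(=O)N(C)OC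
F2 | step 6 | bis-trimethylsilyl dienol ether of F1 | COC(OC)/C(O[Si](C)(C)C)=C(\C=C\[C@@](C)(O[Si](C)(C)C)CC/C=C(\C)C=O)C(=O)N(C)OC
F3 | step 6 | silyl-protected bicyclic aldehyde (rings B and C) | COC(OC)[C@]1(O[Si](C)(C)C)C(C(=O)N(C)OC)=C[C@@H]2[C@H](CC[C@]2(C)O[Si](C)(C)C)[C@@]1(C)C=O
F4 | step 6 | silyl-protected vinyl epoxide | COC(OC)[C@]1(O[Si](C)(C)C)C(C(=O)N(C)OC)=C[C@@H]2[C@H](CC[C@]2(C)O[Si](C)(C)C)[C@@]1(C)C3OC3C=C(C)C
F5 | step 9 | 2-methylbut-3-yn-2-yl methyl carbonate | COC(=O)OC(C)(C)C#C
F6 | step 9 | E-allylic alcohol with tertiary allylic carbonate (dioxanone intact) | COC(OC)[C@]12OC(C)(C)OC(=O)C1=C[C@@H]3[C@H](CC[C@]3(C)O)[C@@]2(C)C(O)/C=C/C(C)(C)OC(=O)OC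
F7 | step 9 | hydroxy amide carbonate | COC(OC)[C@]1(O)C(C(=O)N(C)OC)=C[C@@H]2[C@H](CC[C@]2(C)O)[C@@]1(C)C(O)/C=C/C(C)(C)OC(=O)OC
F8 | step 5 | E-alkenyl pinacol boronate of 6 | CC1(C)OB(/C=C/[C@@](C)(O)CC/C=C(\C)C=O)OC1(C)C
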